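# Proposed synthesis of abyssinone-IV (14) by a chiral-acid-controlled ortho-quinone methide/styrene cycloaddition

Assumption: which antipode of the chiral acid leads to the 2S series cannot be derived safely on paper, so it is fixed in a first trial with both antipodes.

## Analysis of the target

The target is a flavanone. Ring A is a benzo ring with a free hydroxyl at C7, ring C is the fused dihydropyranone (O1, C2, C3, C4=O, C4a, C8a), and ring B is an aryl group on C2 whose 4'-hydroxyl sits between two 3-methylbut-2-enyl (prenyl) groups at C3' and C5'. There is a single stereocentre, C2 (S), a benzylic ether carbon with no second centre to relay from, so it has to be set by a reagent or catalyst. It is configurationally fragile: C3–H is alpha to the ketone and O1 is a phenoxide leaving group, so base opens ring C to the achiral 2'-hydroxychalcone and recloses it. The prenyl groups are the other weak point: strong acid cyclises them onto the neighbouring phenol, oxidants dehydrogenate them, and hydrogenation is excluded. The difficulty is therefore to create C2 with absolute control away from base, and to end with deprotections that are neither basic nor strongly acidic. The strategy rests on ring C: its bonds O1–C2 and C3–C4 enclose a two-carbon unit, C2–C3, which is exactly the vinyl group of a ring B styrene. The remaining four atoms, O1–C8a–C4a–C4, are a salicylaldehyde in which C4 already stands at the aldehyde oxidation level, that is, a latent ortho-quinone methide heterodiene.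

## Retrosynthetic reasoning

**14 from 13.** The last operation should only uncover the two phenols. In 13 both are silyl ethers (triisopropylsilyl on O7, tert-butyldimethylsilyl on O4'), because buffered fluoride is the one deprotection that neither opens ring C nor cyclises a prenyl group onto its phenol. No skeletal bond is cut.

**13 from 12 from 11.** The C4 carbonyl is traced back to a C4 ether. Ketone 13 comes from alcohol 12 by oxidation, and 12 from methyl ether 11 by exchange of the alkoxy group in aqueous acid. C4 of 11 is a benzylic ether activated by O1 (ortho) and O7 (para), so it ionises easily, and neither operation touches C2. The gain is that the ketone, which makes C2 labile, appears only after all acid chemistry is over. The C4 configuration is given up on purpose.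

**11 from 3 and 9 (through 10).** The bonds cut are O1–C2 and C3–C4. These are the two bonds that join the ring A half to the ring B half, so the cut gives two aromatic pieces of similar size and forms ring C and the C2 centre in one event. Other cuts are worse: closing O1–C2 alone would be the reversible oxa-Michael addition that racemises flavanones, and cuts inside ring A would mean building a ring that can be bought. The forward reaction has to turn acetal 3 into the methoxy ortho-quinone methide 10 with a chiral Brønsted acid. The methide must then take up the vinyl group of 9 with the CH2 end at the methide carbon, on one face only, and in preference to the two prenyl alkenes.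

**3 from 2 from 1.** Acetal 3 is the dimethyl acetal of aldehyde 2, which is the mono-silyl ether of 1. The ortho hydroxyl stays free because it supplies the proton that is lost when the methide forms.

**9 from 8 from 7.** The vinyl C=C bond is cut back to aldehyde 8 (methylenation) and the silyl ether to phenol 7. The ring B oxygen is capped in 9 for two reasons: a free para-vinylphenol could add to 10 through oxygen, and it would make the C2–O1 bond of the adduct acid-labile by para-quinone methide formation.

**7 from 6 from 4 and 5.** The two aryl–CH2 bonds are cut one at a time. Aldehyde 7 goes back to the mono-prenyl phenol 6 and one equivalent of 5, and 6 goes back to 4 and a second equivalent of 5. Each forward step is an ortho C-alkylation of a phenoxide whose para position is blocked by the formyl group. Separating the two alkylations lets the O-alkylated by-product be removed before the second prenyl group is introduced.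

## Alternatives that were turned down

**Alternative 1:** The two aryl–CH2 bonds at C3' and C5' are cut last. The enantiopure dibromoflavanone A2 would be coupled twice with the prenyl tin reagent A3 under zerovalent palladium catalysis to give A1, followed by removal of the pivalate and the methoxymethyl ether.
- For: the ring system and C2 exist before the delicate prenyl groups do, and A2 can draw on established asymmetric flavanone chemistry. On certainty of enantiocontrol this plan is stronger than the chosen one, which depends on an untested asymmetric step.
- Against: both couplings are ortho to the methoxymethyl ether, so incomplete coupling and protodebromination are likely. Allyl transposition at tin can give reverse-prenyl isomers. The hot coupling exposes a base- and heat-sensitive flavanone to ring opening.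
- Against, endgame: the pivalate of A1 needs base (chalcone opening, racemisation) and the methoxymethyl ether needs acid next to two prenyl groups (chroman formation).
- Comparison: the key step of this plan closes no ring and sets no centre. The chosen route makes ring C and C2 in one convergent step and ends with a near-neutral fluoride step.

**Alternative 2:** Ring A itself is disconnected (O1–C8a and C4a–C5). An open-chain hydroxy polyketone that already carries the C2 hydroxyl would be folded by acid: the C2 hydroxyl condenses with the C8a carbonyl to a dihydropyranone, the unmasked C5 aldehyde condenses with C4a, and ring A aromatises to A4.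
- For: C2 would come from a well-understood asymmetric aldol or reduction on an acyclic chain and would never be formed by an oxa-Michael step. On reliability of the stereocentre this plan is again stronger.
- Against: most of the steps are spent making a resorcinol ring that is available as 1. The polycarbonyl chain has many enol forms and several competing cyclisation modes. The beta-hydroxy ketone can dehydrate under the acid that folds it, which destroys C2. The same acid meets two prenyl groups, and the acetate of A4 comes off only with base.
- Comparison: the chosen route keeps both aromatic rings intact from commercial material and forms only the two bonds that join them, in fewer steps.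

**Alternative 3:** O1–C8a and C4a–C4 are cut. Fluoride would unmask a 3-chloroaryne from an ortho-silylaryl triflate, the carbinol oxygen of the beta-hydroxy ester A6 would add at the aryne carbon distal to chlorine, and the aryl anion would acylate on the ester to close ring C and give A5.
- For: the stereocentre is bought with robust asymmetric hydrogenation or aldol chemistry and the new C–O bond forms at oxygen, not at the centre. This is the strongest of the three on stereochemical security, and it is convergent.
- Against: the chlorine is a steering atom that the target lacks. Its reductive removal in the presence of two trisubstituted alkenes and a ketone is awkward. The substituted aryne precursor needs its own multistep synthesis.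
- Against, conditions: the alkoxide of A6 can undergo retro-aldol cleavage or elimination to the cinnamate, the flavanone A5 sits in a basic fluoride medium, and two methoxymethyl ethers must finally be removed with acid beside a prenylated phenol.
- Comparison: the chosen route needs no steering atom and nothing to remove but silyl groups. The price is reliance on a new asymmetric step.

Key step: step 7

## Route

Step 1
Reactants: 1 2,4-dihydroxybenzaldehyde
Product: 2 2-hydroxy-4-(triisopropylsilyloxy)benzaldehyde
Conditions: iPr3SiCl (1.05 equiv), imidazole, CH2Cl2, 0 °C to rt
Reagents that add atoms: triisopropylsilyl chloride, CC(C)[Si](Cl)(C(C)C)C(C)C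
Why: Silyl ether formation at a phenol; the C4 hydroxyl is free and the more acidic one, whereas the C2 hydroxyl is tied up in a hydrogen bond to the formyl oxygen, so one equivalent of the bulky chloride should go to O4 only.

Step 2
Reactants: 2 2-hydroxy-4-(triisopropylsilyloxy)benzaldehyde
Product: 3 2-(dimethoxymethyl)-5-(triisopropylsilyloxy)phenol
Conditions: HC(OMe)3, MeOH, pyridinium p-toluenesulfonate (cat.), rt; Et3N quench, concentrated and used without chromatography
Reagents that add atoms: trimethyl orthoformate, COC(OC)OC; methanol, CO
Why: Acid-catalysed acetalisation with the orthoformate as water scavenger; the aryl silyl ether tolerates weakly acidic methanol, and the product is neutralised and carried on crude because ortho-hydroxybenzaldehyde acetals ionise easily.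

Step 3
Reactants: 4 4-hydroxybenzaldehyde; 5 prenyl bromide (1-bromo-3-methylbut-2-ene)
Product: 6 4-hydroxy-3-(3-methylbut-2-enyl)benzaldehyde
Conditions: 5 (1.1 equiv, slow addition), aq. KOH, 0 °C to rt; then aq. HCl; chromatography
Reagents that add atoms: none
Why: Ortho C-alkylation of a phenoxide in water, where hydrogen bonding to the phenoxide oxygen steers the allylic bromide to carbon and the formyl group blocks the para position; the O-prenyl ether is separated and any 7 already formed is combined with the product of step 4.

Step 4
Reactants: 6 4-hydroxy-3-(3-methylbut-2-enyl)benzaldehyde; 5 prenyl bromide (1-bromo-3-methylbut-2-ene)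
Product: 7 4-hydroxy-3,5-bis(3-methylbut-2-enyl)benzaldehyde
Conditions: 5 (1.2 equiv, slow addition), aq. KOH, 0 °C to rt; then aq. HCl; chromatography
Reagents that add atoms: none
Why: The same aqueous phenoxide C-alkylation at the one ortho carbon that is still free; slow addition in the cold holds back O-alkylation and attack at the already substituted ortho carbon, recovered 6 is recycled, and a modest throughput is accepted in this cheap early step.

Step 5
Reactants: 7 4-hydroxy-3,5-bis(3-methylbut-2-enyl)benzaldehyde
Product: 8 4-(tert-butyldimethylsilyloxy)-3,5-bis(3-methylbut-2-enyl)benzaldehyde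
Conditions: tBuMe2SiCl, imidazole, DMF, rt
Reagents that add atoms: tert-butyldimethylsilyl chloride, CC(C)(C)[Si](C)(C)Cl
Why: Silyl ether formation; the tert-butyldimethylsilyl group is small enough to enter between the two benzylic CH2 groups, survives catalytic acid and leaves with fluoride at the end.

Step 6
Reactants: 8 4-(tert-butyldimethylsilyloxy)-3,5-bis(3-methylbut-2-enyl)benzaldehyde
Product: 9 tert-butyldimethyl[2,6-bis(3-methylbut-2-enyl)-4-vinylphenoxy]silane
Conditions: Ph3PCH3Br (1.3 equiv), n-BuLi (1.2 equiv), THF, 0 °C; then 8, 0 °C to rt
Reagents that add atoms: methyltriphenylphosphonium bromide, C[P+](c1ccccc1)(c1ccccc1)c1ccccc1.[Br-]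
Why: Wittig methylenation of an aromatic aldehyde; a slight deficit of base relative to the phosphonium salt keeps free alkyllithium away from the aryl silyl ether, and the ylide does not touch the prenyl groups.

Step 7
Reactants: 3 2-(dimethoxymethyl)-5-(triisopropylsilyloxy)phenol; 9 tert-butyldimethyl[2,6-bis(3-methylbut-2-enyl)-4-vinylphenoxy]silane
Product: 11 (2S,4S)-2-[4-(tert-butyldimethylsilyloxy)-3,5-bis(3-methylbut-2-enyl)phenyl]-4-methoxy-7-(triisopropylsilyloxy)chroman, via methoxy ortho-quinone methide 10 (not isolated)
Conditions: 3,3'-bis(2,4,6-triisopropylphenyl)-1,1'-binaphthyl-2,2'-diyl N-triflylphosphoramide (5 mol %, of the handedness required for the 2S series), 5 Å MS, toluene, −40 °C, 3 added slowly to 9 (1.3 equiv); Et3N quench; chromatography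
Reagents that add atoms: none
Why: Proposed new method: the acid protonates one methoxy group of 3, methanol leaves, and the oxocarbenium ion hands its phenol proton to the chiral anion, giving the methoxy ortho-quinone methide 10 held to the catalyst by a hydrogen bond at its carbonyl oxygen; the closest known reaction type is the achiral acid-promoted [4+2] cycloaddition of acetal-derived alkoxy ortho-quinone methides with styrenes to cis-2-aryl-4-alkoxychromans, together with chiral phosphoric-acid-type control of ortho-quinone methides made from ortho-hydroxybenzyl alcohols, and the new element is the transfer of that enantiocontrol to the alkoxy methide and a plain styrene. The CH2 terminus of 9 attacks the methide carbon (C3–C4) and the developing benzylic cation at the aryl-bearing carbon is caught by the quinone oxygen (O1–C2), so ring C closes by a concerted but asynchronous inverse-demand hetero-Diels–Alder reaction. The C4 centre is set by the face of the methide that the chiral anion leaves open, and C2 follows from the endo orientation of the aryl group in the same transition state, which puts aryl and methoxy cis and should give (2S,4S). Regioselectivity rests on the polarisation of both partners, nucleophilic CH2 against electrophilic methide carbon. Chemoselectivity for the vinyl group over the two prenyl alkenes rests on its conjugation with the oxygenated arene and on its slim, monosubstituted shape, and the silyl cap keeps the ring B oxygen from adding to 10. Keeping 3 as the limiting partner and adding it slowly holds 10 dilute and leaves no excess methide to attack the prenyl groups of the product, while the sieves take up the methanol. Any trans isomer is removed here, because a trans adduct formed on the same methide face has the opposite configuration at C2.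

Step 8
Reactants: 11 (2S,4S)-2-[4-(tert-butyldimethylsilyloxy)-3,5-bis(3-methylbut-2-enyl)phenyl]-4-methoxy-7-(triisopropylsilyloxy)chroman
Product: 12 (2S)-2-[4-(tert-butyldimethylsilyloxy)-3,5-bis(3-methylbut-2-enyl)phenyl]-7-(triisopropylsilyloxy)chroman-4-ol (expected as a mixture of C4 epimers)
Conditions: CF3CO2H (cat.), THF/H2O 4:1, dilute, 0 °C to rt; aq. NaHCO3
Reagents that add atoms: water, O
Why: Acid-catalysed solvolysis of an activated benzylic ether, the reactivity that underlies cleavage of 2,4-dialkoxybenzyl ethers: the C4 cation is stabilised by O1 (ortho) and the C7 silyloxy group (para) and is trapped by the large excess of water; C2 is not involved and the C4 epimer mixture is without consequence.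

Step 9
Reactants: 12 (2S)-2-[4-(tert-butyldimethylsilyloxy)-3,5-bis(3-methylbut-2-enyl)phenyl]-7-(triisopropylsilyloxy)chroman-4-ol
Product: 13 (S)-2-[4-(tert-butyldimethylsilyloxy)-3,5-bis(3-methylbut-2-enyl)phenyl]-7-(triisopropylsilyloxy)chroman-4-one
Conditions: Dess–Martin periodinane, NaHCO3, CH2Cl2, 0 °C to rt
Reagents that add atoms: none
Why: Dess–Martin oxidation of a secondary benzylic alcohol under bicarbonate buffering; it is neutral, inert to prenyl alkenes and aryl silyl ethers, and free of base that could open ring C, so C2 stays intact while C4 becomes the ketone.

Step 10
Reactants: 13 (S)-2-[4-(tert-butyldimethylsilyloxy)-3,5-bis(3-methylbut-2-enyl)phenyl]-7-(triisopropylsilyloxy)chroman-4-one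
Product: 14 abyssinone-IV, (S)-7-hydroxy-2-[4-hydroxy-3,5-bis(3-methylbut-2-enyl)phenyl]chroman-4-one
Conditions: Bu4NF/AcOH (1:1), THF, 0 °C
Reagents that add atoms: none
Why: Fluoride cleavage of aryl silyl ethers; acetic acid protonates each phenoxide as it forms and keeps the medium from turning basic, which shuts off the retro-oxa-Michael opening to the chalcone that would racemise C2, and no acid strong enough to cyclise a prenyl phenol is present.

## Compound list

1 | 2,4-dihydroxybenzaldehyde | O=Cc1ccc(O)cc1O | starting material
2 | 2-hydroxy-4-(triisopropylsilyloxy)benzaldehyde | O=Cc1ccc(O[Si](C(C)C)(C(C)C)C(C)C)cc1O | intermediate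
3 | 2-(dimethoxymethyl)-5-(triisopropylsilyloxy)phenol | COC(OC)c1ccc(O[Si](C(C)C)(C(C)C)C(C)C)cc1O | intermediate
4 | 4-hydroxybenzaldehyde | O=Cc1ccc(O)cc1 | starting material
5 | prenyl bromide (1-bromo-3-methylbut-2-ene) | CC(C)=CCBr | starting material
6 | 4-hydroxy-3-(3-methylbut-2-enyl)benzaldehyde | CC(C)=CCc1cc(C=O)ccc1O | intermediate
7 | 4-hydroxy-3,5-bis(3-methylbut-2-enyl)benzaldehyde | CC(C)=CCc1cc(C=O)cc(CC=C(C)C)c1O | intermediate
8 | 4-(tert-butyldimethylsilyloxy)-3,5-bis(3-methylbut-2-enyl)benzaldehyde | CC(C)=CCc1cc(C=O)cc(CC=C(C)C)c1O[Si](C)(C)C(C)(C)C | intermediate
9 | tert-butyldimethyl[2,6-bis(3-methylbut-2-enyl)-4-vinylphenoxy]silane | C=Cc1cc(CC=C(C)C)c(O[Si](C)(C)C(C)(C)C)c(CC=C(C)C)c1 | intermediate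
10 | (6E)-6-(methoxymethylidene)-3-(triisopropylsilyloxy)cyclohexa-2,4-dien-1-one (methoxy ortho-quinone methide, not isolated) | CO/C=C1\C=CC(O[Si](C(C)C)(C(C)C)C(C)C)=CC1=O | intermediate
11 | (2S,4S)-2-[4-(tert-butyldimethylsilyloxy)-3,5-bis(3-methylbut-2-enyl)phenyl]-4-methoxy-7-(triisopropylsilyloxy)chroman (2,4-cis) | CC(C)=CCc1cc([C@@H]2C[C@H](OC)c3ccc(O[Si](C(C)C)(C(C)C)C(C)C)cc3O2)cc(CC=C(C)C)c1O[Si](C)(C)C(C)(C)C | intermediate
12 | (2S)-2-[4-(tert-butyldimethylsilyloxy)-3,5-bis(3-methylbut-2-enyl)phenyl]-7-(triisopropylsilyloxy)chroman-4-ol (C4 epimer mixture, C4 left undefined) | CC(C)=CCc1cc([C@@H]2CC(O)c3ccc(O[Si](C(C)C)(C(C)C)C(C)C)cc3O2)cc(CC=C(C)C)c1O[Si](C)(C)C(C)(C)C | intermediate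
13 | (S)-2-[4-(tert-butyldimethylsilyloxy)-3,5-bis(3-methylbut-2-enyl)phenyl]-7-(triisopropylsilyloxy)chroman-4-one | CC(C)=CCc1cc([C@@H]2CC(=O)c3ccc(O[Si](C(C)C)(C(C)C)C(C)C)cc3O2)cc(CC=C(C)C)c1O[Si](C)(C)C(C)(C)C | intermediate
14 | abyssinone-IV, (S)-7-hydroxy-2-[4-hydroxy-3,5-bis(3-methylbut-2-enyl)phenyl]chroman-4-one | CC(C)=CCc1cc([C@@H]2CC(=O)c3ccc(O)cc3O2)cc(CC=C(C)C)c1O | target

## Step count and least certain steps

Total step count: 10. Longest linear sequence: 8 steps (from 4 through steps 3, 4, 5, 6, 7, 8, 9 and 10 to 14); the ring A branch (steps 1 and 2) joins at step 7.

**Step 7 (key step, the proposed new method).**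
- Poor facial selectivity: the methide is oxygen-stabilised and long-lived, and the ion pair with the chiral anion may be too loose.
- Incomplete endo selectivity, which lowers the purity at C2 through the trans isomer unless it is separated.
- Competing attack of the methide on the prenyl alkenes. The silyl ether on ring B is twisted out of the ring plane by its two neighbours, so the vinyl group is less activated than in a simple para-alkoxystyrene.
- Acid-induced oligomerisation of the styrene, and reversible ionisation of the C2–O1 bond of the product at higher temperature.
- Fallback, from 3 and 9 back to 13, with known chemistry. The cycloaddition is run in its known achiral form with catalytic CF3SO3H in CH2Cl2 at −78 °C. This should give racemic cis-2-[4-(tert-butyldimethylsilyloxy)-3,5-bis(3-methylbut-2-enyl)phenyl]-4-methoxy-7-(triisopropylsilyloxy)chroman F1. The conditions of steps 8 and 9 take it to racemic 2-[4-(tert-butyldimethylsilyloxy)-3,5-bis(3-methylbut-2-enyl)phenyl]-7-(triisopropylsilyloxy)chroman-4-ol F2 and to racemic 2-[4-(tert-butyldimethylsilyloxy)-3,5-bis(3-methylbut-2-enyl)phenyl]-7-(triisopropylsilyloxy)chroman-4-one F3. The ketone is then resolved kinetically by asymmetric transfer hydrogenation, an established way to separate flavanone enantiomers. RuCl(p-cymene)(TsDPEN) (TsDPEN = N-tosyl-1,2-diphenylethane-1,2-diamine), in the handedness found to consume the (R)-ketone, is used with HCO2H/Et3N and stopped near half conversion. It should reduce the unwanted enantiomer to (2R,4R)-2-[4-(tert-butyldimethylsilyloxy)-3,5-bis(3-methylbut-2-enyl)phenyl]-7-(triisopropylsilyloxy)chroman-4-ol F4 and leave the (S)-ketone, which is 13. At most half of the material is kept. This fallback cures the enantiocontrol problem only, not competition from the prenyl alkenes.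

**Step 8.**
- The C4 cation may lose a proton from C3 (elimination to the 2H-chromene) or alkylate the electron-rich ring A of a second molecule, instead of being trapped by water.
- Fallback, from 11 directly to 13: oxidative cleavage of the benzylic methyl ether with DDQ in CH2Cl2/pH 7 buffer at 0 °C. Hydride abstraction from C4, which is activated like a 2,4-dialkoxybenzyl ether, gives the methyl oxocarbenium ion; water adds and the hemiketal loses methanol to the ketone in one operation. No new compound is made. Its own hazard is hydride abstraction at C2 or at the benzylic, allylic CH2 groups of ring B, which is why it is the second choice.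

**Step 4 (the second prenylation, and step 3 before it).**
- O-alkylation and geminal dialkylation at the already substituted ortho carbon, with loss of aromaticity, compete with the wanted C-alkylation, so the amount of 7 obtained over the two alkylations may be small.
- Fallback, from 4 back to 7, bypassing 6. Bromination of 4 with Br2 in AcOH gives 3,5-dibromo-4-hydroxybenzaldehyde F5. Protection with MeOCH2Cl/iPr2NEt gives 3,5-dibromo-4-(methoxymethoxy)benzaldehyde F6. Twofold Stille coupling with tributyl(3-methylbut-2-enyl)stannane A3 and Pd(PPh3)4 in DMF at 100 °C gives 4-(methoxymethoxy)-3,5-bis(3-methylbut-2-enyl)benzaldehyde F7. Removal of the acetal with dilute HCl in MeOH at rt returns 7; the para formyl group makes the phenol a poor nucleophile toward its own prenyl groups.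

**Step 2.**
- The acetal may revert to the aldehyde or self-condense through the methide during work-up and storage.
- Fallback, from 2 straight to 11: the acetal is not isolated. Aldehyde 2, HC(OMe)3 and 9 are combined with the acid catalyst so that 3 and then 10 form in the flask, the three-component form of the same cycloaddition. No new compound is made.

## Further compounds

F1 | step 7 | racemic cis-2-[4-(tert-butyldimethylsilyloxy)-3,5-bis(3-methylbut-2-enyl)phenyl]-4-methoxy-7-(triisopropylsilyloxy)chroman (racemate, drawn without configuration) | CC(C)=CCc1cc(C2CC(OC)c3ccc(O[Si](C(C)C)(C(C)C)C(C)C)cc3O2)cc(CC=C(C)C)c1O[Si](C)(C)C(C)(C)C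
F2 | step 7 | racemic 2-[4-(tert-butyldimethylsilyloxy)-3,5-bis(3-methylbut-2-enyl)phenyl]-7-(triisopropylsilyloxy)chroman-4-ol (racemate, C4 epimer mixture) | CC(C)=CCc1cc(C2CC(O)c3ccc(O[Si](C(C)C)(C(C)C)C(C)C)cc3O2)cc(CC=C(C)C)c1O[Si](C)(C)C(C)(C)C
F3 | step 7 | racemic 2-[4-(tert-butyldimethylsilyloxy)-3,5-bis(3-methylbut-2-enyl)phenyl]-7-(triisopropylsilyloxy)chroman-4-one (racemate) | CC(C)=CCc1cc(C2CC(=O)c3ccc(O[Si](C(C)C)(C(C)C)C(C)C)cc3O2)cc(CC=C(C)C)c1O[Si](C)(C)C(C)(C)C
F4 | step 7 | (2R,4R)-2-[4-(tert-butyldimethylsilyloxy)-3,5-bis(3-methylbut-2-enyl)phenyl]-7-(triisopropylsilyloxy)chroman-4-ol | CC(C)=CCc1cc([C@H]2C[C@@H](O)c3ccc(O[Si](C(C)C)(C(C)C)C(C)C)cc3O2)cc(CC=C(C)C)c1O[Si](C)(C)C(C)(C)C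
F0 | step 8 | none | none
F5 | step 4 | 3,5-dibromo-4-hydroxybenzaldehyde | O=Cc1cc(Br)c(O)c(Br)c1
F6 | step 4 | 3,5-dibromo-4-(methoxymethoxy)benzaldehyde | COCOc1c(Br)cc(C=O)cc1Br
F7 | step 4 | 4-(methoxymethoxy)-3,5-bis(3-methylbut-2-enyl)benzaldehyde | COCOc1c(CC=C(C)C)cc(C=O)cc1CC=C(C)C
F0 | step 2 | none | none
A1 | alternative 1 | (S)-2-[4-(methoxymethoxy)-3,5-bis(3-methylbut-2-enyl)phenyl]-4-oxochroman-7-yl pivalate | CC(C)=CCc1cc([C@@H]2CC(=O)c3ccc(OC(=O)C(C)(C)C)cc3O2)cc(CC=C(C)C)c1OCOC
A2 | alternative 1 | (S)-2-[3,5-dibromo-4-(methoxymethoxy)phenyl]-4-oxochroman-7-yl pivalate | COCOc1c(Br)cc([C@@H]2CC(=O)c3ccc(OC(=O)C(C)(C)C)cc3O2)cc1Br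
A3 | alternative 1 | tributyl(3-methylbut-2-enyl)stannane | CCCC[Sn](CCCC)(CCCC)CC=C(C)C
A4 | alternative 2 | (S)-4-(7-hydroxy-4-oxochroman-2-yl)-2,6-bis(3-methylbut-2-enyl)phenyl acetate | CC(C)=CCc1cc([C@@H]2CC(=O)c3ccc(O)cc3O2)cc(CC=C(C)C)c1OC(C)=O
A5 | alternative 3 | (S)-5-chloro-7-(methoxymethoxy)-2-[4-(methoxymethoxy)-3,5-bis(3-methylbut-2-enyl)phenyl]chroman-4-one | CC(C)=CCc1cc([C@@H]2CC(=O)c3c(Cl)cc(OCOC)cc3O2)cc(CC=C(C)C)c1OCOC
A6 | alternative 3 | methyl (S)-3-hydroxy-3-[4-(methoxymethoxy)-3,5-bis(3-methylbut-2-enyl)phenyl]propanoate | COC(=O)C[C@H](O)c1cc(CC=C(C)C)c(OCOC)c(CC=C(C)C)c1
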